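## Retrosynthetic overview

1. The target comes from its hexakis-MOM ether by one global deprotection.
2. The cyclohexene comes from a 2-aroyl-1-methyl-1-(2-arylethenyl)cyclobutane by a stepwise, Lewis-acid four-to-six ring expansion. The ring bond between the aroyl carbon and the quaternary carbon is re-formed at the benzylic alkene terminus, and the existing aryl-bearing centre steers the two new ones.
3. The cyclobutane comes from an enantioselective crossed [2+2] photocycloaddition of a 2'-hydroxychalcone with a 1-(benzofuran-5-yl)-3-methylbuta-1,3-diene.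
4. The chalcone comes from a Claisen–Schmidt condensation of an acetophenone and a benzaldehyde, both made from resorcinol.
5. The diene comes from olefination of a benzofuran-5-carbaldehyde, built by Sonogashira coupling/cycloisomerisation after C–H borylation/oxidation and formylation of a resorcinol bis-ether. Rings are formed in the order benzofuran, cyclobutane, cyclohexene.

## Assumptions

- 7 and 12 are bought as the MOM ethers of resorcinol and 3-bromophenol (otherwise each is one step with MOMCl).
- The sense of induction in step 11 is checked in the first run; the route is written for the t-BuPyBox enantiomer that delivers 21.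
- 21 is carried forward as a mixture of epimers at its quaternary carbon; that centre becomes planar in step 12.

## Route

Step 1
Reactants: 1 benzene-1,3-diol (resorcinol)
Product: 2 1-(2,4-dihydroxyphenyl)ethan-1-one
Conditions: AcOH, ZnCl2, 140 °C
Reagents that add atoms: acetic acid, CC(=O)O
Why: Nencki (Friedel–Crafts-type) acylation of resorcinol goes para to one hydroxyl and ortho to the other, a standard preparation with no stereocentre involved.

Step 2
Reactants: 2 1-(2,4-dihydroxyphenyl)ethan-1-one
Product: 3 1-[2-hydroxy-4-(methoxymethoxy)phenyl]ethan-1-one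
Conditions: MOMCl (1.1 equiv), K2CO3, acetone, 0 °C → rt
Reagents that add atoms: chloromethyl methyl ether, COCCl
Why: Williamson-type O-alkylation (MOM protection) takes only the 4-hydroxyl because the 2-hydroxyl is hydrogen-bonded to the ketone.

Step 3
Reactants: 1 benzene-1,3-diol (resorcinol)
Product: 4 2,4-dihydroxybenzaldehyde
Conditions: POCl3, DMF, MeCN, −15 °C → rt; then H2O, 50 °C
Reagents that add atoms: N,N-dimethylformamide, CN(C)C=O; water, O
Why: Vilsmeier–Haack formylation of resorcinol occurs at C4 (para/ortho to the two hydroxyls) and the iminium salt is hydrolysed to the aldehyde.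

Step 4
Reactants: 4 2,4-dihydroxybenzaldehyde
Product: 5 2,4-bis(methoxymethoxy)benzaldehyde
Conditions: MOMCl (2.6 equiv), K2CO3, acetone, reflux
Reagents that add atoms: chloromethyl methyl ether, COCCl
Why: Williamson-type MOM protection with excess reagent and heat also alkylates the chelated 2-hydroxyl, giving a base-stable aldehyde for the aldol step.

Step 5
Reactants: 3 1-[2-hydroxy-4-(methoxymethoxy)phenyl]ethan-1-one; 5 2,4-bis(methoxymethoxy)benzaldehyde
Product: 6 (2E)-3-[2,4-bis(methoxymethoxy)phenyl]-1-[2-hydroxy-4-(methoxymethoxy)phenyl]prop-2-en-1-one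
Conditions: KOH (50% aq.), EtOH, rt, 24 h; then AcOH to pH 6
Reagents that add atoms: none
Why: Claisen–Schmidt aldol condensation with E1cB dehydration gives the conjugated (E)-enone, and MOM ethers are stable to hydroxide.

Step 6
Reactants: 7 1,3-bis(methoxymethoxy)benzene
Product: 9 3,5-bis(methoxymethoxy)phenol, via pinacol arylboronate 8 (not isolated)
Conditions: B2pin2 (0.6 equiv), [Ir(OMe)(cod)]2 (1.5 mol%), 4,4'-di-tert-butyl-2,2'-bipyridine (3 mol%), THF, 80 °C; then 30% H2O2, NaOH (aq.), 0 °C
Reagents that add atoms: hydrogen peroxide, OO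
Why: Iridium-catalysed C–H borylation is sterically controlled and takes only the position meta to both ethers, and basic peroxide oxidation converts the C–B bond to C–O without touching the MOM groups.

Step 7
Reactants: 9 3,5-bis(methoxymethoxy)phenol
Product: 10 4-hydroxy-2,6-bis(methoxymethoxy)benzaldehyde
Conditions: n-BuLi (2.4 equiv), TMEDA, THF, −78 → 0 °C; DMF, −78 °C → rt; aq. HCl to pH 5, 0 °C
Reagents that add atoms: N,N-dimethylformamide, CN(C)C=O
Why: Directed ortho-metalation: after O-lithiation the second equivalent removes the only proton flanked by two MOM-oxy groups (cooperative directing groups, remote from the phenoxide), and DMF formylates that symmetric position as a single regioisomer.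

Step 8
Reactants: 10 4-hydroxy-2,6-bis(methoxymethoxy)benzaldehyde
Product: 11 4-hydroxy-3-iodo-2,6-bis(methoxymethoxy)benzaldehyde
Conditions: NIS (1.0 equiv), MeCN, 0 °C, dark
Reagents that add atoms: N-iodosuccinimide, O=C1CCC(=O)N1I
Why: Electrophilic aromatic iodination takes one of the two equivalent positions ortho to the free phenol, and the aldehyde tempers the ring enough to stop at mono-iodination.

Step 9
Reactants: 12 1-bromo-3-(methoxymethoxy)benzene; 13 ethynyl(trimethyl)silane; 11 4-hydroxy-3-iodo-2,6-bis(methoxymethoxy)benzaldehyde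
Product: 17 4,6-bis(methoxymethoxy)-2-[3-(methoxymethoxy)phenyl]-1-benzofuran-5-carbaldehyde, via silylated arylalkyne 14 (not isolated), via terminal arylalkyne 15 (not isolated), via alkynylphenol 16 (not isolated)
Conditions: 12, 13 (1.05 equiv), PdCl2(PPh3)2 (4 mol%), CuI (8 mol%), Et3N, DMF, 70 °C (sealed); then 11, DBU, H2O, 70 °C
Reagents that add atoms: none
Why: One-pot double Sonogashira coupling (bromide first, then in-situ desilylation and coupling with the more reactive aryl iodide) followed by base/copper-promoted 5-endo-dig cycloisomerisation of the ortho-alkynylphenol gives the 2-arylbenzofuran.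

Step 10
Reactants: 18 3-bromo-2-methylprop-1-ene; 17 4,6-bis(methoxymethoxy)-2-[3-(methoxymethoxy)phenyl]-1-benzofuran-5-carbaldehyde
Product: 20 4,6-bis(methoxymethoxy)-2-[3-(methoxymethoxy)phenyl]-5-[(1E)-3-methylbuta-1,3-dien-1-yl]-1-benzofuran, via allylic phosphonate 19 (not isolated)
Conditions: 18, P(OEt)3, neat, 130 °C (EtBr distilled off); then THF, n-BuLi, −78 °C; HMPA, 17, −78 °C → rt
Reagents that add atoms: none
Why: Michaelis–Arbuzov reaction followed by Horner–Wadsworth–Emmons olefination with the lithiated allylic phosphonate gives the terminal (E)-1-aryl-1,3-diene.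

Step 11
Reactants: 6 (2E)-3-[2,4-bis(methoxymethoxy)phenyl]-1-[2-hydroxy-4-(methoxymethoxy)phenyl]prop-2-en-1-one; 20 4,6-bis(methoxymethoxy)-2-[3-(methoxymethoxy)phenyl]-5-[(1E)-3-methylbuta-1,3-dien-1-yl]-1-benzofuran
Product: 21 {(1R,4S)-2-[(E)-2-{4,6-bis(methoxymethoxy)-2-[3-(methoxymethoxy)phenyl]-1-benzofuran-5-yl}ethenyl]-4-[2,4-bis(methoxymethoxy)phenyl]-2-methylcyclobutyl}[2-hydroxy-4-(methoxymethoxy)phenyl]methanone (aroyl and aryl trans; both C2 epimers)
Conditions: 6 (2 equiv), 20 (1 equiv), Sc(OTf)3 (10 mol%), t-BuPyBox (15 mol%, enantiomer that gives (1R,4S)-21), Ru(bpy)3(PF6)2 (2.5 mol%), iPrOAc/MeCN 3:1, degassed, blue LEDs (450 nm), rt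
Reagents that add atoms: none
Why: Lewis-acid-catalysed triplet energy-transfer crossed [2+2] photocycloaddition: only chalcone chelated to the chiral scandium–PyBox complex is sensitised, its β-carbon adds to the CH2 terminus of the diene on the open face (setting the aryl-bearing centre S), and the stabilised 1,4-diradical closes at the tertiary carbon with aroyl and aryl trans (1R).

Step 12
Reactants: 21 {(1R,4S)-2-[(E)-2-{4,6-bis(methoxymethoxy)-2-[3-(methoxymethoxy)phenyl]-1-benzofuran-5-yl}ethenyl]-4-[2,4-bis(methoxymethoxy)phenyl]-2-methylcyclobutyl}[2-hydroxy-4-(methoxymethoxy)phenyl]methanone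
Product: 22 {(1R,2R,6S)-2-{4,6-bis(methoxymethoxy)-2-[3-(methoxymethoxy)phenyl]-1-benzofuran-5-yl}-6-[2,4-bis(methoxymethoxy)phenyl]-4-methylcyclohex-3-en-1-yl}[2-hydroxy-4-(methoxymethoxy)phenyl]methanone (all-trans)
Conditions: Sc(OTf)3 (10 mol%), 2,6-di-tert-butylpyridine (20 mol%), 4 Å MS, CH2Cl2 (0.01 M), −20 °C → rt
Reagents that add atoms: none
Why: Proposed new method: a stepwise, ionic four-to-six ring expansion of a 2-aroyl-1-alkenylcyclobutane in which Sc(OTf)3 chelates the 2-hydroxyaryl ketone, the ring bond between the aroyl carbon and the quaternary carbon ionises to a scandium enolate tethered to an allyl cation strongly stabilised by the trioxygenated benzofuranyl ring, and the enolate carbon recloses on the benzylic terminus through a half-chair with all three substituents equatorial, so the untouched aryl-bearing centre (S) relays its configuration to the two new centres (1R,2R, all-trans, also the thermodynamic isomer since closure is reversible) and both C2 epimers of 21 converge; the closest known reaction types are Lewis-acid ring opening/annulation of donor–acceptor cyclobutanes through 1,4-zwitterions and the vinylcyclobutane-to-cyclohexene rearrangement.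

Step 13
Reactants: 22 {(1R,2R,6S)-2-{4,6-bis(methoxymethoxy)-2-[3-(methoxymethoxy)phenyl]-1-benzofuran-5-yl}-6-[2,4-bis(methoxymethoxy)phenyl]-4-methylcyclohex-3-en-1-yl}[2-hydroxy-4-(methoxymethoxy)phenyl]methanone
Product: 24 (2,4-dihydroxyphenyl){(1R,2R,6S)-6-(2,4-dihydroxyphenyl)-2-[4,6-dihydroxy-2-(3-hydroxyphenyl)-1-benzofuran-5-yl]-4-methylcyclohex-3-en-1-yl}methanone, via hexakis(trimethylsilyl) ether 23 (not isolated)
Conditions: TMSOTf (14 equiv), 2,2'-bipyridyl (20 equiv), CH2Cl2/MeCN, 0 °C → rt; then H2O, rt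
Reagents that add atoms: none
Why: Silyl triflate/2,2'-bipyridyl acetal exchange turns each aryl MOM ether into a silyl ether that water hydrolyses, a buffered non-protic MOM cleavage that leaves the trisubstituted alkene and the three stereocentres alone (any enolisation at C1 returns the all-trans, most stable isomer).

## Compound list

1 | benzene-1,3-diol (resorcinol) | Oc1cccc(O)c1 | starting material
2 | 1-(2,4-dihydroxyphenyl)ethan-1-one | CC(=O)c1ccc(O)cc1O | intermediate
3 | 1-[2-hydroxy-4-(methoxymethoxy)phenyl]ethan-1-one | CC(=O)c1ccc(OCOC)cc1O | intermediate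
4 | 2,4-dihydroxybenzaldehyde | O=Cc1ccc(O)cc1O | intermediate
5 | 2,4-bis(methoxymethoxy)benzaldehyde | O=Cc1ccc(OCOC)cc1OCOC | intermediate
6 | (2E)-3-[2,4-bis(methoxymethoxy)phenyl]-1-[2-hydroxy-4-(methoxymethoxy)phenyl]prop-2-en-1-one | O=C(/C=C/c1ccc(OCOC)cc1OCOC)c1ccc(OCOC)cc1O | intermediate
7 | 1,3-bis(methoxymethoxy)benzene | COCOc1cccc(OCOC)c1 | starting material
8 | 2-[3,5-bis(methoxymethoxy)phenyl]-4,4,5,5-tetramethyl-1,3,2-dioxaborolane | COCOc1cc(OCOC)cc(B2OC(C)(C)C(C)(C)O2)c1 | intermediate
9 | 3,5-bis(methoxymethoxy)phenol | COCOc1cc(O)cc(OCOC)c1 | intermediate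
10 | 4-hydroxy-2,6-bis(methoxymethoxy)benzaldehyde | O=Cc1c(OCOC)cc(O)cc1OCOC | intermediate
11 | 4-hydroxy-3-iodo-2,6-bis(methoxymethoxy)benzaldehyde | O=Cc1c(OCOC)cc(O)c(I)c1OCOC | intermediate
12 | 1-bromo-3-(methoxymethoxy)benzene | COCOc1cccc(Br)c1 | starting material
13 | ethynyl(trimethyl)silane | C#C[Si](C)(C)C | starting material
14 | {[3-(methoxymethoxy)phenyl]ethynyl}(trimethyl)silane | COCOc1cccc(C#C[Si](C)(C)C)c1 | intermediate
15 | 1-ethynyl-3-(methoxymethoxy)benzene | COCOc1cccc(C#C)c1 | intermediate
16 | 4-hydroxy-2,6-bis(methoxymethoxy)-3-{[3-(methoxymethoxy)phenyl]ethynyl}benzaldehyde | O=Cc1c(OCOC)cc(O)c(C#Cc2cccc(OCOC)c2)c1OCOC | intermediate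
17 | 4,6-bis(methoxymethoxy)-2-[3-(methoxymethoxy)phenyl]-1-benzofuran-5-carbaldehyde | O=Cc1c(OCOC)cc2oc(-c3cccc(OCOC)c3)cc2c1OCOC | intermediate
18 | 3-bromo-2-methylprop-1-ene | CC(=C)CBr | starting material
19 | diethyl (2-methylprop-2-en-1-yl)phosphonate | CCOP(=O)(CC(C)=C)OCC | intermediate
20 | 4,6-bis(methoxymethoxy)-2-[3-(methoxymethoxy)phenyl]-5-[(1E)-3-methylbuta-1,3-dien-1-yl]-1-benzofuran | CC(=C)/C=C/c1c(OCOC)cc2oc(-c3cccc(OCOC)c3)cc2c1OCOC | intermediate
21 | {(1R,4S)-2-[(E)-2-{4,6-bis(methoxymethoxy)-2-[3-(methoxymethoxy)phenyl]-1-benzofuran-5-yl}ethenyl]-4-[2,4-bis(methoxymethoxy)phenyl]-2-methylcyclobutyl}[2-hydroxy-4-(methoxymethoxy)phenyl]methanone, mixture of epimers at C2 (that centre is left undefined in the SMILES) | CC1(/C=C/c2c(OCOC)cc3oc(-c4cccc(OCOC)c4)cc3c2OCOC)C[C@H](c2ccc(OCOC)cc2OCOC)[C@H]1C(=O)c1ccc(OCOC)cc1O | intermediate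
22 | {(1R,2R,6S)-2-{4,6-bis(methoxymethoxy)-2-[3-(methoxymethoxy)phenyl]-1-benzofuran-5-yl}-6-[2,4-bis(methoxymethoxy)phenyl]-4-methylcyclohex-3-en-1-yl}[2-hydroxy-4-(methoxymethoxy)phenyl]methanone | CC1=C[C@@H](c2c(OCOC)cc3oc(-c4cccc(OCOC)c4)cc3c2OCOC)[C@H](C(=O)c2ccc(OCOC)cc2O)[C@@H](c2ccc(OCOC)cc2OCOC)C1 | intermediate
23 | {(1R,2R,6S)-2-{4,6-bis[(trimethylsilyl)oxy]-2-{3-[(trimethylsilyl)oxy]phenyl}-1-benzofuran-5-yl}-6-{2,4-bis[(trimethylsilyl)oxy]phenyl}-4-methylcyclohex-3-en-1-yl}{2-hydroxy-4-[(trimethylsilyl)oxy]phenyl}methanone | CC1=C[C@@H](c2c(O[Si](C)(C)C)cc3oc(-c4cccc(O[Si](C)(C)C)c4)cc3c2O[Si](C)(C)C)[C@H](C(=O)c2ccc(O[Si](C)(C)C)cc2O)[C@@H](c2ccc(O[Si](C)(C)C)cc2O[Si](C)(C)C)C1 | intermediate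
24 | (2,4-dihydroxyphenyl){(1R,2R,6S)-6-(2,4-dihydroxyphenyl)-2-[4,6-dihydroxy-2-(3-hydroxyphenyl)-1-benzofuran-5-yl]-4-methylcyclohex-3-en-1-yl}methanone (CNP0221531.1) | CC1=C[C@@H](c2c(O)cc3oc(-c4cccc(O)c4)cc3c2O)[C@H](C(=O)c2ccc(O)cc2O)[C@@H](c2ccc(O)cc2O)C1 | target

## Step count

Total step count: 13.
Longest linear sequence: 8 steps (7 → 24, steps 6 to 13).

## Steps most likely to fail, with fallbacks

**Step 12 (the new ring expansion).** The ion pair may fragment to 6 and 20, which would recombine with loss of enantiopurity, or lose a proton to an open-chain triene. The fallback uses known chemistry, sets out from 6 and 20 and comes back at 22. Chalcone 6 is bound in situ as its chiral borate (BH3·THF, AcOH, VANOL of the enantiomer that gives the (1R,2R,6S) series, THF, rt). The activated chelate undergoes the established asymmetric Diels–Alder reaction with diene 20, and the exo (all-trans) adduct is separated from the endo isomer by chromatography to give 22 directly. This fallback makes no compound outside the list (F0).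

**Step 11 (photocycloaddition with the precious aryl diene).** The sensitiser may also excite the extended aryl diene, a dark scandium-catalysed addition may compete, and 20 cannot be used in the large excess that simple dienes allow. The fallback sets out from 6 and 17 and comes back at 21; step 10 is then not needed.
- Chalcone 6 is irradiated under the same scandium/PyBox/Ru(bpy)3(PF6)2 conditions (ligand of the appropriate handedness for F1) with excess 2-methylbuta-1,3-diene (CC(=C)C=C), a simple diene of the established substrate class. This gives {(1R,4S)-4-[2,4-bis(methoxymethoxy)phenyl]-2-ethenyl-2-methylcyclobutyl}[2-hydroxy-4-(methoxymethoxy)phenyl]methanone F1.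
- Aldehyde 17 is methylenated (MePPh3Br, KOtBu, THF) to 5-ethenyl-4,6-bis(methoxymethoxy)-2-[3-(methoxymethoxy)phenyl]-1-benzofuran F2.
- Cross-metathesis of F1 with F2 (second-generation Hoveyda–Grubbs catalyst, RuCl2(H2IMes)(=CH-C6H4-2-OiPr), toluene, 60 °C, ethene swept out) gives the (E)-alkene 21. This metathesis joins two hindered alkenes and may need forcing conditions.

**Step 7 (metalation of a lithium phenoxide).** The phenoxide charge slows the second deprotonation and metalation may be incomplete. The fallback sets out from 9 and comes back at 10.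
- The phenol is silylated (TIPSCl, imidazole, DMF) to [3,5-bis(methoxymethoxy)phenoxy]tri(propan-2-yl)silane F3.
- Ordinary directed ortho-metalation between the two MOM-oxy groups (n-BuLi, TMEDA, THF, 0 °C; then DMF) gives 2,6-bis(methoxymethoxy)-4-{[tri(propan-2-yl)silyl]oxy}benzaldehyde F4.
- TBAF (THF, 0 °C) frees the phenol to give 10.

## Further compounds

F0 | step 12 | none | none
F1 | step 11 | {(1R,4S)-4-[2,4-bis(methoxymethoxy)phenyl]-2-ethenyl-2-methylcyclobutyl}[2-hydroxy-4-(methoxymethoxy)phenyl]methanone (both C2 epimers) | CC1(C=C)C[C@H](c2ccc(OCOC)cc2OCOC)[C@H]1C(=O)c1ccc(OCOC)cc1O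
F2 | step 11 | 5-ethenyl-4,6-bis(methoxymethoxy)-2-[3-(methoxymethoxy)phenyl]-1-benzofuran | C=Cc1c(OCOC)cc2oc(-c3cccc(OCOC)c3)cc2c1OCOC
F3 | step 7 | [3,5-bis(methoxymethoxy)phenoxy]tri(propan-2-yl)silane | COCOc1cc(OCOC)cc(O[Si](C(C)C)(C(C)C)C(C)C)c1
F4 | step 7 | 2,6-bis(methoxymethoxy)-4-{[tri(propan-2-yl)silyl]oxy}benzaldehyde | O=Cc1c(OCOC)cc(O[Si](C(C)C)(C(C)C)C(C)C)cc1OCOC
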